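(The earlier runs and the new flask come from a simulation from invented constants.)

**The ratio.** If starting material has two ways to go and is used up, the end depends on the ratio of their rates, not on either rate. Here the flasks are these:

the same everywhere: starting material 20 mM
- Friday's: reagent 11 mM; second substrate 4 mM; protic impurity 6 mM; temperature 20 °C; run made earlier
- Thursday's: reagent 16 mM; second substrate 4 mM; protic impurity 6 mM; temperature 40 °C; run made earlier
- alpha: reagent 22.0 mM; second substrate 4.00 mM; protic impurity 6.00 mM; temperature 25 °C; time 12 min
- zeta: reagent 22.0 mM; second substrate 4.00 mM; protic impurity 6.00 mM; temperature 55 °C; time 12 min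
- epsilon: reagent 22.0 mM; second substrate 4.00 mM; protic impurity 6.00 mM; at 25 °C until 2.5 min, from then on at 55 °C; time 12 min

| run | time / min | target / % | starting material / % |
|---|---|---|---|
| Friday's | 1.33 | 8.8 | 21.5 |
| Friday's | 3.00 | 11.4 | 9.9 |
| Friday's | 4.00 | 12.5 | 7.6 |
| Friday's | 6.00 | 13.3 | 4.5 |
| Friday's | 8.00 | 14.5 | 3.2 |
| Thursday's | 0.333 | 17.3 | 27.2 |
| Thursday's | 1.00 | 24.1 | 9.2 |
| Thursday's | 1.33 | 25.6 | 6.3 |
| Thursday's | 2.50 | 28.2 | 2.3 |
| Thursday's | 4.00 | 29.6 | 1.4 |

(each reading ± 0.5 percentage points)

- percent here means starting material units held: one homo dimer counts as two
- steps under discussion: starting material + reagent -> target; second substrate + reagent -> second product; starting material + second substrate -> cross product; 2 starting material -> homo dimer; second substrate + protic impurity -> quenched substrate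

- the flask with the highest amount of target, in percent of the starting material charged ("all alike" if they lie within 1.5 percentage points) (alpha / zeta / epsilon / all alike)
- final target, as a percentage of the starting material charged, in alpha
- final target, as a percentage of the starting material charged, in zeta
- final target, as a percentage of the starting material charged, in epsilon

Let a be the fraction of starting material left and r the free reagent, both as fractions of the starting material charged. The reckoning takes r as the reagent charge less the second substrate, less the target formed. Target making then runs at σ·r/a times the rate at which dimer loss uses starting material, where σ, the selectivity factor, is taken to depend on temperature.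

**Two readings.** Between its first and third readings, Thursday's run gained target at 0.659 of the dimer loss, which gives σ = 0.286 as a reading. Friday's run, read the same way, gives 0.217. Taking ln σ as straight in temperature, alpha has 0.232, and the selectivity factor at zeta's temperature is 0.353.

**The slowing.** Dimer loss slows with the square of a, target making with a and r once each, so the ratio climbs while a falls faster than r. Integrating the ratio, with m = 1/σ − 1 and r₀ the free reagent at the start, gives a final r of r₀ times the m-th root of r₀/(m + r₀). The target is the difference between r₀ and that final r. This reckoning gives alpha 33.6% and zeta 40.9%. Friday's run, colder and with less reagent, had 9.9% starting material left at 3.00 min, so epsilon should land near alpha.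

**The forecast.** It says zeta, with alpha 31%, zeta 39.5% and epsilon 31.5%, on the ground that “Heat therefore favours target”. The reckoning above stands higher for alpha and for zeta, in the same order.

    starting material + reagent → target (k = 29.0 L mol⁻¹ min⁻¹, Ea = 58.0 kJ mol⁻¹)
    second substrate + reagent → second product (k = 340 L mol⁻¹ min⁻¹, Ea = 53.0 kJ mol⁻¹)
    starting material + second substrate → cross product (k = 7.70 L mol⁻¹ min⁻¹, Ea = 38.0 kJ mol⁻¹)
    2 starting material → homo dimer (k = 76.0 L mol⁻¹ min⁻¹, Ea = 38.0 kJ mol⁻¹)
    second substrate + protic impurity → quenched substrate (k = 16.0 L mol⁻¹ min⁻¹, Ea = 65.0 kJ mol⁻¹)
    (constants at 25 °C)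

**The result.** Zeta holds 44.1% target, alpha 31.0% and epsilon 31.7%, so zeta leads. In zeta the ratio of target making to dimer loss is 0.44 at the start, against 0.388 from σ, and 0.76 at 0.0905 min. A neighbouring flask, zeta with the charge of second substrate raised to 16 mM, is reckoned with the same σ at 19.7%. That neighbouring flask holds 26.9% target, less than alpha's 31.0%, and its second product stands at 15.1 mM.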